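**Retrosynthetic overview**

- Ring atoms are numbered as in shikimic acid: C1 carries CO2Me, C1=C2 is the double bond, C3 carries OAc, C4 the propanoate, C5 the (2R)-2-methylbutanoate, C6 is CH2. The C4 propanoate is traced back to a C4 propanoyl (ethyl ketone) group by Baeyer–Villiger oxidation with retention.
- The cyclohexene, the only ring, is then opened by one catalytic enantioselective Diels–Alder disconnection that makes C6–C5 and C3–C4 together and sets C3, C4 and C5. The diene is methyl (3E)-4-acetoxy-2-methylidenebut-3-enoate (C3–C2–C1–C6, already carrying OAc and CO2Me). The dienophile is (1E)-3-oxopent-1-en-1-yl (2R)-2-methylbutanoate (C4–C5, already carrying the C5 ester and the future C4 ester).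
- Enabling feature: the C1=C2 double bond of the cyclohexene lies between C6H2 and the oxygen-bearing C3, so the ring is a Diels–Alder retron. The trans C4/C5 oxygens map onto an E-dienophile, and the cis C3/C4 oxygens onto an endo transition state once the C4 oxygen is written as a ketone.
- The diene comes from a Wittig-derived 4-oxo-enoate by dienol acetylation; the dienophile comes from (2R)-2-methylbutanoic acid and pent-1-yn-3-one.

Key step: step 5

Assumption: the SMILES is read as 3R,4S,5R in the ring (the shikimate configuration) and R in the 2-methylbutanoyl group, and (2R)-2-methylbutanoic acid is taken as a commercial, enantiopure starting material.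

**Step 1**
Reactants: 1 pent-1-yn-3-ol (racemic); 2 (2R)-2-methylbutanoic acid
Product: 4 (1E)-3-oxopent-1-en-1-yl (2R)-2-methylbutanoate, via pent-1-yn-3-one 3 (not isolated)
Conditions: 2-iodoxybenzoic acid (IBX, 1.3 equiv), EtOAc, 75 °C; filter; then 2, N-methylmorpholine (10 mol %), 0 °C → rt
Reagents that add atoms: none
Why: IBX oxidises the propargylic alcohol to the ynone without touching the alkyne, and the tertiary amine then catalyses conjugate addition of the carboxylic acid to the ynone (amine-catalysed oxa-Michael addition to an activated alkyne), which should give the E enol ester under thermodynamic control while the cold, weakly basic medium leaves the stereocentre of 2 untouched.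

**Step 2**
Reactants: 5 methyl 2-(triphenyl-λ5-phosphanylidene)propanoate; 6 2,2-dimethoxyacetaldehyde (commercial 60 % aqueous solution)
Product: 7 methyl (2E)-4,4-dimethoxy-2-methylbut-2-enoate
Conditions: CH2Cl2, rt
Reagents that add atoms: none
Why: Wittig olefination with an α-methyl-stabilised ylide should give the E trisubstituted enoate (ester trans to the acetal carbon) under the usual control of stabilised ylides.

**Step 3**
Reactants: 7 methyl (2E)-4,4-dimethoxy-2-methylbut-2-enoate
Product: 8 methyl (2E)-2-methyl-4-oxobut-2-enoate
Conditions: aq. HCl (1 M), THF, rt
Reagents that add atoms: water, O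
Why: Acid-catalysed hydrolysis of the dimethyl acetal releases the conjugated aldehyde, and the E geometry keeps aldehyde and ester apart so that no hydroxybutenolide can form.

**Step 4**
Reactants: 8 methyl (2E)-2-methyl-4-oxobut-2-enoate
Product: 9 methyl (3E)-4-(acetyloxy)-2-methylidenebut-3-enoate
Conditions: Ac2O, Et3N, DMAP (5 mol %), BHT (trace), CH2Cl2, 0 °C → rt; used promptly, stored cold
Reagents that add atoms: acetic anhydride, CC(=O)OC(C)=O
Why: Vinylogous (γ) deprotonation of the enal at the C2 methyl group followed by O-acetylation of the dienolate is the standard dienol acetate synthesis (as for 1-acetoxybutadiene from crotonaldehyde) and should favour the E enol acetate, the isomer that cycloadds readily, with any Z isomer removed by chromatography.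

**Step 5**
Reactants: 9 methyl (3E)-4-(acetyloxy)-2-methylidenebut-3-enoate; 4 (1E)-3-oxopent-1-en-1-yl (2R)-2-methylbutanoate
Product: 10 methyl (3R,4S,5R)-3-(acetyloxy)-5-{[(2R)-2-methylbutanoyl]oxy}-4-propanoylcyclohex-1-ene-1-carboxylate
Conditions: (R)-o-tolyl-CBS-oxazaborolidine [(R)-3,3-diphenyl-1-(2-methylphenyl)tetrahydro-1H,3H-pyrrolo[1,2-c][1,3,2]oxazaborole] (20 mol %), Tf2NH (20 mol %), CH2Cl2, −78 → −40 °C, 9 (2 equiv) added slowly; pH 7 buffer quench
Reagents that add atoms: none
Why: The protonated oxazaborolidine binds the ketone oxygen of 4, the most Lewis-basic carbonyl present, and lowers its LUMO, and diene 9 then adds in a concerted but asynchronous normal-demand [4+2] cycloaddition in which its CH2 terminus bonds first to the acyloxy-bearing β-carbon; the closest known reaction type is the oxazaborolidinium-catalysed enantioselective Diels–Alder reaction of acyclic enones and acrylates with oxygenated butadienes, and this pairing of an ester-bearing acetoxydiene with a β-acyloxy enone is untested. The cyclohexene ring is closed by this intermolecular suprafacial–suprafacial [4+2] mode, which makes both ring bonds at once and leaves the new double bond already conjugated to the ester. The trans relationship between the C4 acyl group and the C5 acyloxy group is carried over stereospecifically from the E geometry of 4, and the cis relationship between the C3 acetate and the C4 acyl group follows from the endo orientation of the catalyst-bound carbonyl towards the E-configured acetoxydiene. The absolute configuration is set by the catalyst, which shields one face of the coordinated enone; by analogy with acrylate and enone dienophiles the (R)-catalyst is expected to deliver the (3R,4S,5R) adduct, and the resident (R)-acyl stereocentre is too remote to interfere but makes any ring-enantiomeric adduct a diastereomer that can be removed. Regioselectivity is required and is secured by both diene substituents, because the acetoxy donor at one terminus and the ester on the adjacent inner carbon both place the larger HOMO coefficient on the CH2 terminus, which pairs with the electrophilic β-carbon of the enone. Chemoselectivity over Diels–Alder dimerisation of 9 is addressed by activating only the dienophile, working cold and adding 9 slowly.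

**Step 6**
Reactants: 10 methyl (3R,4S,5R)-3-(acetyloxy)-5-{[(2R)-2-methylbutanoyl]oxy}-4-propanoylcyclohex-1-ene-1-carboxylate
Product: 11 methyl (3R,4S,5R)-3-(acetyloxy)-5-{[(2R)-2-methylbutanoyl]oxy}-4-(propanoyloxy)cyclohex-1-ene-1-carboxylate (CNP0403577.1)
Conditions: mCPBA (2 equiv), CH2Cl2, 0 °C → rt
Reagents that add atoms: 3-chloroperoxybenzoic acid (mCPBA), OOC(=O)c1cccc(Cl)c1
Why: Baeyer–Villiger oxidation should proceed through the Criegee adduct with migration of the secondary ring carbon C4 in preference to the primary ethyl group and with retention of configuration at C4, while the ester-conjugated C1=C2 double bond is too electron-poor to be epoxidised by mCPBA at room temperature.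

**Compound list**

1 | pent-1-yn-3-ol (racemic) | CCC(O)C#C | starting material
2 | (2R)-2-methylbutanoic acid | CC[C@@H](C)C(=O)O | starting material
3 | pent-1-yn-3-one | CCC(=O)C#C | intermediate (not isolated)
4 | (1E)-3-oxopent-1-en-1-yl (2R)-2-methylbutanoate | CCC(=O)/C=C/OC(=O)[C@H](C)CC | intermediate
5 | methyl 2-(triphenyl-λ5-phosphanylidene)propanoate | COC(=O)C(C)=P(c1ccccc1)(c1ccccc1)c1ccccc1 | starting material
6 | 2,2-dimethoxyacetaldehyde | COC(OC)C=O | starting material
7 | methyl (2E)-4,4-dimethoxy-2-methylbut-2-enoate | COC(OC)/C=C(\C)C(=O)OC | intermediate
8 | methyl (2E)-2-methyl-4-oxobut-2-enoate | O=C/C=C(\C)C(=O)OC | intermediate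
9 | methyl (3E)-4-(acetyloxy)-2-methylidenebut-3-enoate | CC(=O)O/C=C/C(=C)C(=O)OC | intermediate
10 | methyl (3R,4S,5R)-3-(acetyloxy)-5-{[(2R)-2-methylbutanoyl]oxy}-4-propanoylcyclohex-1-ene-1-carboxylate | CCC(=O)[C@@H]1[C@H](OC(C)=O)C=C(C(=O)OC)C[C@H]1OC(=O)[C@H](C)CC | intermediate
11 | methyl (3R,4S,5R)-3-(acetyloxy)-5-{[(2R)-2-methylbutanoyl]oxy}-4-(propanoyloxy)cyclohex-1-ene-1-carboxylate | CCC(=O)O[C@@H]1[C@H](OC(C)=O)C=C(C(=O)OC)C[C@H]1OC(=O)[C@H](C)CC | target

**Step count**

Total step count: 6. Longest linear sequence: 5 steps (steps 2, 3, 4, 5, 6).

**Steps most likely to fail**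

Step 5. The cycloaddition may stall, because an ester-bearing diene and a donor-substituted enone are both of modest reactivity at low temperature. Diene 9 may also be consumed by Diels–Alder dimerisation, or the catalyst may bind other carbonyl groups and lose facial control. If only the sense of induction is wrong, the enantiomeric catalyst is used.

Step 6. Oxygen insertion into an electron-poor, hindered ketone may be slow, migration of the ethyl group may compete with migration of C4, and acid may promote β-elimination of an acyloxy group on prolonged exposure. The fallback runs from 10 to 11 and makes no new compound (F0). It is an enzymatic Baeyer–Villiger oxidation with an isolated flavin-dependent Baeyer–Villiger monooxygenase (cyclohexanone monooxygenase or phenylacetone monooxygenase type), O2 and catalytic NADPH recycled by glucose and glucose dehydrogenase, in pH 7.5 buffer with a cosolvent. The enzyme-bound flavin peroxide takes the place of the peracid, so the Criegee step runs at neutral pH without free peracid, and a panel of such enzymes would be screened for migration of the ring carbon.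

Step 4. Vinylogous enolisation may lose out to amine-triggered conjugate addition and oligomerisation of the electrophilic 4-oxo-enoate, the enol acetate may form with poor E/Z control, and the product diene may dimerise on handling. The fallback sets out from 8 and returns at 10. Aldehyde 8 is converted with TBSOTf and Et3N (CH2Cl2, −78 → 0 °C) into the silyl dienol ether methyl (3E)-4-{[tert-butyl(dimethyl)silyl]oxy}-2-methylidenebut-3-enoate F1, a more electron-rich diene formed under soft enolisation. Cycloaddition of F1 with 4 under the conditions of step 5 should give methyl (3R,4S,5R)-3-{[tert-butyl(dimethyl)silyl]oxy}-5-{[(2R)-2-methylbutanoyl]oxy}-4-propanoylcyclohex-1-ene-1-carboxylate F2. HF·pyridine (THF, 0 °C) frees the alcohol methyl (3R,4R,5R)-3-hydroxy-5-{[(2R)-2-methylbutanoyl]oxy}-4-propanoylcyclohex-1-ene-1-carboxylate F3, which is acetylated at once (Ac2O, pyridine, 0 °C) to 10.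

**Further compounds**

F0 | step 6 | none | none
F1 | step 4 | methyl (3E)-4-{[tert-butyl(dimethyl)silyl]oxy}-2-methylidenebut-3-enoate | C=C(C(=O)OC)/C=C/O[Si](C)(C)C(C)(C)C
F2 | step 4 | methyl (3R,4S,5R)-3-{[tert-butyl(dimethyl)silyl]oxy}-5-{[(2R)-2-methylbutanoyl]oxy}-4-propanoylcyclohex-1-ene-1-carboxylate | CCC(=O)[C@@H]1[C@H](O[Si](C)(C)C(C)(C)C)C=C(C(=O)OC)C[C@H]1OC(=O)[C@H](C)CC
F3 | step 4 | methyl (3R,4R,5R)-3-hydroxy-5-{[(2R)-2-methylbutanoyl]oxy}-4-propanoylcyclohex-1-ene-1-carboxylate | CCC(=O)[C@@H]1[C@H](O)C=C(C(=O)OC)C[C@H]1OC(=O)[C@H](C)CC
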